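**Strategy.** Numbering the tetronic acid ring O1–C2(=O)–C3(Me)=C4(OH)–C5, C5 is the α-carbon of the masked C4 ketone and O1 a carboxylate oxygen, two sites of like (nucleophilic) polarity. The route unites them by polarity reversal: C5 is turned into an electrophilic chloride, set as the S chloride by enamine catalysis, and the C2 carboxylate of a γ-chloro-β-keto acid closes the lactone ring at O1–C5 by 5-exo-tet displacement with inversion, giving the free (5R)-tetronic acid in one operation. Both methyl stereocentres are bought in the citronellal series; an alkynyl tetronic acid and an E-alkenyl iodide are joined last by hydroboration and Suzuki–Miyaura coupling.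

Key step: step 6

Assumption: the (2R,5R)-2,5-diphenylpyrrolidine/NCS chlorination is taken to give the 2S chloride by steric shielding of one enamine face; if the sense is opposite, the (2S,5S) catalyst is used with no other change.
Assumption: (R)-citronellal, (R)-citronellyl bromide and 3-(bromomethyl)furan are taken as purchasable in high chemical and (where relevant) enantiomeric purity.

**Step 1**
Reactants: 1 (R)-citronellal [(3R)-3,7-dimethyloct-6-enal]
Product: 3 (3R)-3,7-dimethyloct-6-en-1-yne, via alkenyl nonaflate 2 (not isolated)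
Conditions: C4F9SO2F (1.2 equiv), P2-Et phosphazene base (2.5 equiv), DMF, −30 °C to rt
Reagents that add atoms: none
Why: O-sulfonylation of the aldehyde enolate gives the enol nonaflate, which loses nonaflate by E2 elimination in the same flask (aldehyde-to-terminal-alkyne dehydration via an enol sulfonate); the stereocentre is β to the carbonyl and should not be touched.

**Step 2**
Reactants: 3 (3R)-3,7-dimethyloct-6-en-1-yne
Product: 4 (4R)-4-methylhex-5-ynal
Conditions: O3, CH2Cl2, −78 °C (Sudan Red 7B end point); then PPh3, −78 °C to rt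
Reagents that add atoms: ozone, [O-][O+]=O
Why: Ozonolysis with reductive work-up, in which the electron-rich trisubstituted alkene should react far faster than the terminal alkyne, and the dye end point guards against over-oxidation.

**Step 3**
Reactants: 4 (4R)-4-methylhex-5-ynal
Product: 5 (2S,4R)-2-chloro-4-methylhex-5-ynal (used crude)
Conditions: NCS (1.3 equiv), (2R,5R)-2,5-diphenylpyrrolidine (10 mol %), CH2Cl2, 0 °C to rt; pentane, filtration
Reagents that add atoms: N-chlorosuccinimide, O=C1CCC(=O)N1Cl
Why: Enamine-catalysed α-chlorination of an aldehyde, in which the C2-symmetric amine shields one enamine face so that the new C–Cl centre (2S) is set under catalyst control, independent of the remote methyl centre.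

**Step 4**
Reactants: 5 (2S,4R)-2-chloro-4-methylhex-5-ynal; 6 tert-butyl propanoate
Product: 8 tert-butyl (4S,6R)-4-chloro-3-hydroxy-2,6-dimethyloct-7-ynoate (epimers at C2/C3), via lithium enolate 7 (not isolated)
Conditions: 6, LDA (commercial solution), THF, −78 °C; then 5, −78 °C; AcOH quench at −78 °C
Reagents that add atoms: none
Why: Lithium ester-enolate aldol addition at −78 °C should be faster than enolisation or epoxide closure of the α-chloroaldehyde, and the two new centres (C2, C3) are erased later, so their configuration is immaterial.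

**Step 5**
Reactants: 8 tert-butyl (4S,6R)-4-chloro-3-hydroxy-2,6-dimethyloct-7-ynoate
Product: 9 tert-butyl (4S,6R)-4-chloro-2,6-dimethyl-3-oxooct-7-ynoate
Conditions: Dess–Martin periodinane (1.5 equiv), CH2Cl2, 0 °C to rt
Reagents that add atoms: none
Why: Dess–Martin oxidation of the secondary alcohol to the β-keto ester under non-basic conditions; the chloride-bearing centre should hold because the 1,3-dicarbonyl unit enolises toward C2, not toward C4.

**Step 6**
Reactants: 9 tert-butyl (4S,6R)-4-chloro-2,6-dimethyl-3-oxooct-7-ynoate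
Product: 11 (5R)-4-hydroxy-3-methyl-5-[(2R)-2-methylbut-3-yn-1-yl]furan-2(5H)-one, via β-keto acid 10 (not isolated)
Conditions: TFA/CH2Cl2 (1:3), 0 °C to rt, evaporation below 25 °C; then NaHCO3 (3 equiv), DMF, rt; 1 M HCl work-up
Reagents that add atoms: none
Why: Acidolysis of the tert-butyl ester gives β-keto acid 10, whose carboxylate (bicarbonate) attacks C5 from the face opposite chloride in an intramolecular SN2 displacement that forms the O1–C5 bond; the resulting furan-2,4-dione enolises to the tetronic acid and is deprotonated, which should make the closure irreversible. The closest known reaction type is the classical tetronic acid synthesis by lactonisation of γ-halo-acetoacetates, run here on a stereodefined secondary chloride. The lactone ring closes in the 5-exo-tet mode. C5 is the only stereocentre formed and is controlled by the configuration of the C–Cl centre set in step 3: inversion converts the 4S chloride into the 5R lactone, while the methyl centre is a spectator. The step needs O-alkylation by the carboxylate rather than C3-alkylation (Favorskii pathway), elimination or decarboxylation, and no epimerisation before closure; under bicarbonate the carboxylate is the only strongly nucleophilic site, the α-keto chloride is a good SN2 electrophile, and the 1,3-dicarbonyl unit enolises toward C3, not toward C5.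

**Step 7**
Reactants: 12 (R)-citronellyl bromide [(6R)-8-bromo-2,6-dimethyloct-2-ene]; 13 3-(bromomethyl)furan
Product: 15 3-[(4S)-4,8-dimethylnon-7-en-1-yl]furan, via Grignard reagent 14 (not isolated)
Conditions: 12, Mg, THF, rt to 40 °C; then 13, Li2CuCl4 (3 mol %), THF, −78 to 0 °C
Reagents that add atoms: none
Why: Copper-catalysed sp3–sp3 cross-coupling of a primary alkyl Grignard reagent with a reactive furylmethyl bromide; the stereocentre is remote and untouched.

**Step 8**
Reactants: 15 3-[(4S)-4,8-dimethylnon-7-en-1-yl]furan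
Product: 17 (4S)-7-(furan-3-yl)-4-methylheptan-1-ol, via aldehyde 16 (not isolated)
Conditions: OsO4 (2 mol %), NaIO4 (4 equiv), 2,6-lutidine, dioxane/H2O (3:1), rt; then NaBH4, MeOH, 0 °C
Reagents that add atoms: osmium tetroxide (oxygen carrier, reoxidised by periodate), O=[Os](=O)(=O)=O; sodium periodate, [Na+].[O-]I(=O)(=O)=O
Why: Lemieux–Johnson cleavage, in which OsO4 should dihydroxylate the electron-rich trisubstituted alkene in preference to the aromatic furan (ozone is avoided for that reason), periodate cleaves the diol and borohydride reduces the aldehyde in the same flask.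

**Step 9**
Reactants: 17 (4S)-7-(furan-3-yl)-4-methylheptan-1-ol
Product: 18 3-[(4S)-7-iodo-4-methylheptyl]furan
Conditions: I2, PPh3, imidazole, CH2Cl2, 0 °C to rt
Reagents that add atoms: iodine, II
Why: Appel-type iodination of a primary alcohol through the alkoxyphosphonium iodide (SN2), under conditions a 3-alkylfuran should tolerate.

**Step 10**
Reactants: 18 3-[(4S)-7-iodo-4-methylheptyl]furan
Product: 19 3-[(4R)-4-methylnon-8-yn-1-yl]furan
Conditions: LiC≡CH·H2NCH2CH2NH2, DMSO, 10 °C to rt
Reagents that add atoms: lithium acetylide–ethylenediamine complex, [Li]C#C.NCCN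
Why: SN2 alkylation of lithium acetylide by a primary iodide in DMSO (acetylide alkylation); the descriptor changes only through CIP priorities.

**Step 11**
Reactants: 19 3-[(4R)-4-methylnon-8-yn-1-yl]furan
Product: 21 3-[(4S,8E)-9-iodo-4,8-dimethylnon-8-en-1-yl]furan, via alkenylalane 20 (not isolated)
Conditions: Me3Al (2.5 equiv), Cp2ZrCl2 (0.25 equiv), CH2Cl2, 0 °C to rt; then I2, THF, −30 to 0 °C
Reagents that add atoms: trimethylaluminium, C[Al](C)C; iodine, II
Why: Zirconium-catalysed syn carboalumination (Negishi carboalumination) places methyl on the internal and aluminium on the terminal alkyne carbon, and iodinolysis of the C–Al bond with retention should fix the E trisubstituted alkene.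

**Step 12**
Reactants: 11 (5R)-4-hydroxy-3-methyl-5-[(2R)-2-methylbut-3-yn-1-yl]furan-2(5H)-one; 21 3-[(4S,8E)-9-iodo-4,8-dimethylnon-8-en-1-yl]furan
Product: 23 (5R)-5-[(2R,3E,5E,10R)-13-(furan-3-yl)-2,6,10-trimethyltrideca-3,5-dien-1-yl]-4-hydroxy-3-methylfuran-2(5H)-one, via alkenylborane 22 (not isolated)
Conditions: Cy2BH (2.2 equiv, made in the flask from BH3·SMe2 and cyclohexene), THF, 0 °C to rt; then 21, Pd(PPh3)4 (5 mol %, zerovalent palladium), 3 M aq NaOH, THF, 45 °C; 1 M HCl work-up
Reagents that add atoms: none
Why: Syn, anti-Markovnikov hydroboration of the terminal alkyne by the hindered dialkylborane (the first equivalent is taken up by the acidic enol as a borinate, an in situ protection) followed by Suzuki–Miyaura coupling with the alkenyl iodide should retain both alkene geometries and give the E,E-diene.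

**Compound list**
1 | (R)-citronellal, (3R)-3,7-dimethyloct-6-enal | CC(C)=CCC[C@@H](C)CC=O | starting material
2 | (3R)-3,7-dimethylocta-1,6-dien-1-yl nonafluorobutane-1-sulfonate (E/Z mixture) | CC(C)=CCC[C@@H](C)C=COS(=O)(=O)C(F)(F)C(F)(F)C(F)(F)C(F)(F)F | intermediate
3 | (3R)-3,7-dimethyloct-6-en-1-yne | CC(C)=CCC[C@@H](C)C#C | intermediate
4 | (4R)-4-methylhex-5-ynal | O=CCC[C@@H](C)C#C | intermediate
5 | (2S,4R)-2-chloro-4-methylhex-5-ynal | O=C[C@@H](Cl)C[C@@H](C)C#C | intermediate
6 | tert-butyl propanoate | CCC(=O)OC(C)(C)C | starting material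
7 | lithium (E)-1-tert-butoxyprop-1-en-1-olate | C/C=C(/O[Li])OC(C)(C)C | intermediate
8 | tert-butyl (4S,6R)-4-chloro-3-hydroxy-2,6-dimethyloct-7-ynoate (epimers at C2/C3) | CC(C(=O)OC(C)(C)C)C(O)[C@H](C[C@@H](C)C#C)Cl | intermediate
9 | tert-butyl (4S,6R)-4-chloro-2,6-dimethyl-3-oxooct-7-ynoate (epimers at C2) | CC(C(=O)OC(C)(C)C)C(=O)[C@H](C[C@@H](C)C#C)Cl | intermediate
10 | (4S,6R)-4-chloro-2,6-dimethyl-3-oxooct-7-ynoic acid | CC(C(=O)O)C(=O)[C@H](C[C@@H](C)C#C)Cl | intermediate
11 | (5R)-4-hydroxy-3-methyl-5-[(2R)-2-methylbut-3-yn-1-yl]furan-2(5H)-one | CC1=C(O)[C@@H](C[C@@H](C)C#C)OC1=O | intermediate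
12 | (R)-citronellyl bromide, (6R)-8-bromo-2,6-dimethyloct-2-ene | CC(C)=CCC[C@@H](C)CCBr | starting material
13 | 3-(bromomethyl)furan | BrCc1ccoc1 | starting material
14 | [(3R)-3,7-dimethyloct-6-en-1-yl]magnesium bromide | CC(C)=CCC[C@@H](C)CC[Mg]Br | intermediate
15 | 3-[(4S)-4,8-dimethylnon-7-en-1-yl]furan | CC(C)=CCC[C@@H](C)CCCc1ccoc1 | intermediate
16 | (4S)-7-(furan-3-yl)-4-methylheptanal | O=CCC[C@@H](C)CCCc1ccoc1 | intermediate
17 | (4S)-7-(furan-3-yl)-4-methylheptan-1-ol | OCCC[C@@H](C)CCCc1ccoc1 | intermediate
18 | 3-[(4S)-7-iodo-4-methylheptyl]furan | ICCC[C@@H](C)CCCc1ccoc1 | intermediate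
19 | 3-[(4R)-4-methylnon-8-yn-1-yl]furan | C#CCCC[C@@H](C)CCCc1ccoc1 | intermediate
20 | [(1E,6S)-9-(furan-3-yl)-2,6-dimethylnon-1-en-1-yl]dimethylalumane | C[Al](C)/C=C(\C)CCC[C@@H](C)CCCc1ccoc1 | intermediate
21 | 3-[(4S,8E)-9-iodo-4,8-dimethylnon-8-en-1-yl]furan | I/C=C(\C)CCC[C@@H](C)CCCc1ccoc1 | intermediate
22 | O-dicyclohexylboryl enolate of 11 carrying an (E)-alkenyl(dicyclohexyl)borane at the former alkyne terminus | CC1=C(OB(C2CCCCC2)C2CCCCC2)[C@@H](C[C@@H](C)/C=C/B(C2CCCCC2)C2CCCCC2)OC1=O | intermediate
23 | (5R)-5-[(2R,3E,5E,10R)-13-(furan-3-yl)-2,6,10-trimethyltrideca-3,5-dien-1-yl]-4-hydroxy-3-methylfuran-2(5H)-one (CNP0246504.1) | CC1=C(O)[C@@H](C[C@@H](C)/C=C/C=C(\C)CCC[C@@H](C)CCCc2ccoc2)OC1=O | target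

**Totals.** Total step count: 12. Longest linear sequence: 7 steps (steps 1–6, then 12); the alkenyl iodide branch is 5 steps (7–11).

**Steps most likely to fail**

Step 6: the free β-keto acid may lose CO2, or displacement of the secondary chloride may be slow enough for chloride exchange or elimination to erode the configuration at C5. The fallback sets out from 9 and reverses the order of events. K2CO3 in MeCN at rt converts 9 into its C3 enolate, whose ester-carbonyl oxygen should displace the chloride with the same inversion and the same ring bond, giving (2R)-5-tert-butoxy-4-methyl-2-[(2R)-2-methylbut-3-yn-1-yl]furan-3(2H)-one F1. Brief TFA/CH2Cl2 then removes the tert-butyl group and comes back to the route at 11; no β-keto acid is involved.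

Step 1: elimination of the enol nonaflate may stall, or the strong base may isomerise the propargylic centre toward the allene and erode its configuration. The fallback sets out from 1 and degrades then rebuilds one carbon under mild base. Condensation with morpholine gives the enamine 4-[(1E,3R)-3,7-dimethylocta-1,6-dien-1-yl]morpholine F2. Its electron-rich C=C is cleaved with O2/CuCl in MeCN to the one-carbon-shorter aldehyde (2R)-2,6-dimethylhept-5-enal F3. Homologation with dimethyl (1-diazo-2-oxopropyl)phosphonate (K2CO3, MeOH, 0 °C, Ohira–Bestmann) comes back to the route at 3.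

Step 12: the acidic enol may interfere with the borane (over-consumption or reduction of the lactone), or the alkenylborane may protodeboronate before transmetalation. The fallback sets out from 11 and uses a protected Negishi coupling. TIPSOTf/Et3N gives (5R)-3-methyl-5-[(2R)-2-methylbut-3-yn-1-yl]-4-[(triisopropylsilyl)oxy]furan-2(5H)-one F4. Hydrozirconation with Cp2Zr(H)Cl, transmetalation with ZnCl2 and coupling with 21 under Pd(PPh3)4 should give (5R)-5-[(2R,3E,5E,10R)-13-(furan-3-yl)-2,6,10-trimethyltrideca-3,5-dien-1-yl]-3-methyl-4-[(triisopropylsilyl)oxy]furan-2(5H)-one F5. Buffered TBAF/AcOH then removes the silyl group and comes back to the route at 23.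

**Further compounds**
F1 | step 6 | (2R)-5-tert-butoxy-4-methyl-2-[(2R)-2-methylbut-3-yn-1-yl]furan-3(2H)-one | CC1=C(OC(C)(C)C)O[C@H](C[C@@H](C)C#C)C1=O
F2 | step 1 | 4-[(1E,3R)-3,7-dimethylocta-1,6-dien-1-yl]morpholine | CC(C)=CCC[C@@H](C)/C=C/N1CCOCC1
F3 | step 1 | (2R)-2,6-dimethylhept-5-enal | CC(C)=CCC[C@@H](C)C=O
F4 | step 12 | (5R)-3-methyl-5-[(2R)-2-methylbut-3-yn-1-yl]-4-[(triisopropylsilyl)oxy]furan-2(5H)-one | CC1=C(O[Si](C(C)C)(C(C)C)C(C)C)[C@@H](C[C@@H](C)C#C)OC1=O
F5 | step 12 | (5R)-5-[(2R,3E,5E,10R)-13-(furan-3-yl)-2,6,10-trimethyltrideca-3,5-dien-1-yl]-3-methyl-4-[(triisopropylsilyl)oxy]furan-2(5H)-one | CC1=C(O[Si](C(C)C)(C(C)C)C(C)C)[C@@H](C[C@@H](C)/C=C/C=C(\C)CCC[C@@H](C)CCCc2ccoc2)OC1=O
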